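**Retrosynthetic overview**

1. Target 25 ⇐ cis-lactone 22 (only silyl/ester changes) ⇐ ten-membered (4E,6Z)-diene 19 + 2-bromoacrylic acid 20. A palladium-catalysed [3+2] heteroannulation forms O–C6 and C11–C7, and with them the whole α-methylene-γ-butyrolactone and both ring-fusion stereocentres.
2. Enabling feature: in the lactone ring the O–C6 bond is allylic to the C4=C5 alkene of the ten-membered ring and C7 carries the vinylic carbon C11. The lactone is therefore the 1,2-adduct of a C4=C5–C6=C7 diene (C6–C5–C4 becomes the allylpalladium unit), and its cis fusion is what syn addition to a (Z)-C6=C7 bond gives.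
3. 19 ⇐ ring-closing metathesis (C6=C7) of acyclic trienal 18 ⇐ Horner–Wadsworth–Emmons union (C1=C10) of aldehyde 9 and phosphonate 15.
4. 9 ⇐ copper-catalysed anti-carbomagnesiation of enynol 3 (sets C4=C5); 15 ⇐ (2R)-but-3-ene-1,2-diol 10 (source of C8, the only purchased stereocentre).
5. Ring order: ten-membered carbocycle first (step 11), lactone ring second (step 12).

Key step: step 12

Remark: atom numbers in the text are germacrane positions (ring C1–C10, lactone C11–C13 with C12 the carbonyl and C13 the methylene, formyl C14, hydroxymethyl C15); both enantiomers of but-3-ene-1,2-diol are assumed to be purchasable.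

**Route**

Step 1
Reactants: 1 prop-2-yn-1-ol; 2 bromoethene
Product: 3 pent-4-en-2-yn-1-ol
Conditions: PdCl2(PPh3)2 (2 mol %), CuI (4 mol %), i-Pr2NH, THF, 0 °C to rt
Reagents that add atoms: none
Why: Sonogashira coupling of a terminal alkyne with a vinyl bromide is reliable and tolerates the free hydroxyl group.

Step 2
Reactants: 3 pent-4-en-2-yn-1-ol; 4 2-(2-bromoethyl)-1,3-dioxolane
Product: 7 (2E)-2-[2-(1,3-dioxolan-2-yl)ethyl]penta-2,4-dien-1-ol, via Grignard reagent 5 (not isolated), via alkenylmagnesium chelate 6 (not isolated)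
Conditions: Mg, THF, 30 °C (4 to 5, 3 equiv); then 3, CuI (10 mol %), THF, −20 °C to rt; aq. NH4Cl
Reagents that add atoms: none
Why: Copper-catalysed anti-carbomagnesiation of a propargylic alcohol, in which the magnesium alkoxide directs the alkyl group to the proximal alkyne carbon C4 and holds magnesium on C5 in the five-membered chelate 6, so that protonation should leave the C3 chain cis to the vinyl group and the hydroxymethyl group trans to it (the ring-cis C4=C5 geometry of the target).

Step 3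
Reactants: 7 (2E)-2-[2-(1,3-dioxolan-2-yl)ethyl]penta-2,4-dien-1-ol
Product: 8 tert-butyl{[(2E)-2-[2-(1,3-dioxolan-2-yl)ethyl]penta-2,4-dien-1-yl]oxy}diphenylsilane
Conditions: TBDPSCl, imidazole, CH2Cl2, 0 °C to rt
Reagents that add atoms: tert-butyl(chloro)diphenylsilane (TBDPSCl), CC(C)(C)[Si](Cl)(c1ccccc1)c1ccccc1
Why: Standard silylation of a primary allylic alcohol; the TBDPS ether should survive the dilute acid, base, hydride, metathesis and palladium steps until the end.

Step 4
Reactants: 8 tert-butyl{[(2E)-2-[2-(1,3-dioxolan-2-yl)ethyl]penta-2,4-dien-1-yl]oxy}diphenylsilane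
Product: 9 (4E)-4-[(tert-butyldiphenylsilyloxy)methyl]hepta-4,6-dienal
Conditions: 1 M HCl/THF (1:4), rt
Reagents that add atoms: water, O
Why: Acid hydrolysis of a dioxolane to the aldehyde, under which a primary TBDPS ether and the diene should be stable.

Step 5
Reactants: 10 (2R)-but-3-ene-1,2-diol
Product: 11 (2R)-2-hydroxybut-3-en-1-yl 4-methylbenzenesulfonate
Conditions: TsCl, Et3N, Bu2SnO (2 mol %), CH2Cl2, 0 °C
Reagents that add atoms: 4-methylbenzenesulfonyl chloride (TsCl), Cc1ccc(cc1)S(=O)(=O)Cl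
Why: Tin-catalysed regioselective sulfonylation of the primary hydroxyl of a 1,2-diol (stannylene acetal activation), which leaves the C8 stereocentre untouched.

Step 6
Reactants: 11 (2R)-2-hydroxybut-3-en-1-yl 4-methylbenzenesulfonate
Product: 12 (2R)-2-(triethylsilyloxy)but-3-en-1-yl 4-methylbenzenesulfonate
Conditions: TESCl, imidazole, CH2Cl2, 0 °C
Reagents that add atoms: chlorotriethylsilane (TESCl), CC[Si](Cl)(CC)CC
Why: Standard silylation of a secondary alcohol; the TES ether can later be cleaved by mild acid without loss of the TBDPS ether.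

Step 7
Reactants: 12 (2R)-2-(triethylsilyloxy)but-3-en-1-yl 4-methylbenzenesulfonate; 13 triethyl phosphonoacetate
Product: 15 ethyl (4S)-2-(diethoxyphosphoryl)-4-(triethylsilyloxy)hex-5-enoate (both C2 epimers), via iodide 14 (not isolated)
Conditions: NaH, 13, DMF, 0 °C; then 12, NaI (1 equiv), 60 °C
Reagents that add atoms: none
Why: SN2 alkylation of the sodium phosphonoacetate carbanion by the primary iodide formed in situ by Finkelstein exchange; the C8 stereocentre is not involved and the new C10 centre is lost in step 8.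

Step 8
Reactants: 15 ethyl (4S)-2-(diethoxyphosphoryl)-4-(triethylsilyloxy)hex-5-enoate; 9 (4E)-4-[(tert-butyldiphenylsilyloxy)methyl]hepta-4,6-dienal
Product: 16 ethyl (2E,6E)-6-[(tert-butyldiphenylsilyloxy)methyl]-2-[(2S)-2-(triethylsilyloxy)but-3-en-1-yl]nona-2,6,8-trienoate
Conditions: NaH, THF, 0 °C; then 9, −78 °C to rt
Reagents that add atoms: none
Why: Horner–Wadsworth–Emmons olefination of an α-alkyl phosphonoacetate with an unbranched aldehyde, which should favour the (E)-enoate (ester trans to C2) and so the ring-cis C1=C10 geometry.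

Step 9
Reactants: 16 ethyl (2E,6E)-6-[(tert-butyldiphenylsilyloxy)methyl]-2-[(2S)-2-(triethylsilyloxy)but-3-en-1-yl]nona-2,6,8-trienoate
Product: 17 (2E,6E)-6-[(tert-butyldiphenylsilyloxy)methyl]-2-[(2S)-2-(triethylsilyloxy)but-3-en-1-yl]nona-2,6,8-trien-1-ol
Conditions: i-Bu2AlH (2.2 equiv), CH2Cl2, −78 °C; aq. KNaC4H4O6 (potassium sodium tartrate) work-up
Reagents that add atoms: none
Why: 1,2-Reduction of an enoate to the allylic alcohol by i-Bu2AlH at low temperature, which spares silyl ethers and alkenes.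

Step 10
Reactants: 17 (2E,6E)-6-[(tert-butyldiphenylsilyloxy)methyl]-2-[(2S)-2-(triethylsilyloxy)but-3-en-1-yl]nona-2,6,8-trien-1-ol
Product: 18 (2E,6E)-6-[(tert-butyldiphenylsilyloxy)methyl]-2-[(2S)-2-(triethylsilyloxy)but-3-en-1-yl]nona-2,6,8-trienal
Conditions: MnO2 (excess), CH2Cl2, rt
Reagents that add atoms: none
Why: Chemoselective MnO2 oxidation of a primary allylic alcohol to the enal without alkene isomerisation; this fixes C14 at the aldehyde level while C15 stays protected.

Step 11
Reactants: 18 (2E,6E)-6-[(tert-butyldiphenylsilyloxy)methyl]-2-[(2S)-2-(triethylsilyloxy)but-3-en-1-yl]nona-2,6,8-trienal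
Product: 19 ten-membered trienal, (1E,5E,7Z,9S)-5-[(tert-butyldiphenylsilyloxy)methyl]-9-(triethylsilyloxy)cyclodeca-1,5,7-triene-1-carbaldehyde (germacrane positions: 1(10)E, 4E, 6Z, 8S)
Conditions: RuCl2(H2IMes)(PCy3)(=CHPh) (second-generation Grubbs catalyst, 10 mol %), toluene (1 mM), 80 °C
Reagents that add atoms: none
Why: Diene–ene ring-closing metathesis in which the catalyst loads at the monosubstituted C7 vinyl group and closes on the terminal alkene of the diene (the fully substituted C4 blocks ring-contracting attack on C4=C5); the two pre-set ring-cis trisubstituted alkenes preorganise the chain, and the new C6=C7 bond should form as the (Z)-isomer preferred in a ten-membered ring under the reversible conditions of this catalyst.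

Step 12
Reactants: 19 ten-membered trienal (1(10)E, 4E, 6Z, 8S); 20 2-bromoprop-2-enoic acid
Product: 22 (6S,7S,8S)-15-(tert-butyldiphenylsilyloxy)-8-(triethylsilyloxy)-14-oxogermacra-1(10),4,11(13)-trien-12,6-olide (1(10)E, 4E; H6 and H7 cis; C8–O trans to C7–C11), via allylpalladium carboxylate 21 (not isolated)
Conditions: 20 (2 equiv), Pd(OAc)2 (10 mol %), Ag2CO3 (1.5 equiv), DMF, 60 °C
Reagents that add atoms: none
Why: Zerovalent palladium formed from Pd(OAc)2 inserts into the C–Br bond of 20, the 1-carboxyvinylpalladium adds syn across C6=C7 of the diene with carbon going to C7, and the resulting allylpalladium over C6–C5–C4, which after loss of bromide as AgBr carries the tethered carboxylate on the metal (21), forms the O–C6 bond by inner-sphere C–O reductive elimination on the face that holds palladium. The closest known reaction type is the Larock-type palladium-catalysed heteroannulation of 1,3-dienes, cyclic ones included, with aryl or vinylic halides that bear a carboxylic acid, which gives cis-fused lactones. The γ-lactone closes in the 5-exo mode at the secondary allyl terminus C6 (the seven-membered alternative at the fully substituted C4 is disfavoured), and C4=C5 keeps its ring-cis geometry because C3 stays anti on the allyl unit. C7 is set by peripheral attack on the (Z)-alkene of the ten-membered ring: H8 eclipses the alkene to avoid A1,3 strain with C5, the silyloxy group lies pseudo-equatorially and the ring chain through C9 shields the inner face, so C11 should enter trans to O8, the sense known from the trans-selective peracid epoxidation of medium-ring cycloalk-2-en-1-ols; C6 follows from the syn delivery of oxygen, which gives the cis ring fusion. The step needs site selectivity for the diene over the trisubstituted enal alkene (only the diene leads to a stabilised allyl), C–C bond formation at C7 and not at C4 (C4 is fully substituted), and syn instead of anti C–O formation, for which the phosphine-free, chloride-free, silver-assisted medium is chosen so that the carboxylate stays on the metal.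

Step 13
Reactants: 22 (6S,7S,8S)-15-(tert-butyldiphenylsilyloxy)-8-(triethylsilyloxy)-14-oxogermacra-1(10),4,11(13)-trien-12,6-olide
Product: 23 (6S,7R,8S)-15-(tert-butyldiphenylsilyloxy)-8-hydroxy-14-oxogermacra-1(10),4,11(13)-trien-12,6-olide (same spatial arrangement as 22; the C7 descriptor changes only because silicon is lost)
Conditions: AcOH/THF/H2O (3:1:1), rt
Reagents that add atoms: none
Why: Mild aqueous acid cleaves a secondary TES ether while a primary TBDPS ether, the enal and the α-methylene lactone should be unaffected.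

Step 14
Reactants: 23 (6S,7R,8S)-15-(tert-butyldiphenylsilyloxy)-8-hydroxy-14-oxogermacra-1(10),4,11(13)-trien-12,6-olide
Product: 24 (6S,7R,8S)-15-(tert-butyldiphenylsilyloxy)-8-(3-methylbutanoyloxy)-14-oxogermacra-1(10),4,11(13)-trien-12,6-olide
Conditions: (i-BuCO)2O, Et3N, DMAP (cat.), CH2Cl2, 0 °C to rt
Reagents that add atoms: 3-methylbutanoic anhydride, CC(C)CC(=O)OC(=O)CC(C)C
Why: DMAP-catalysed acyl transfer to the secondary C8 alcohol (Steglich-type acylation), with no stereocentre involved.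

Step 15
Reactants: 24 (6S,7R,8S)-15-(tert-butyldiphenylsilyloxy)-8-(3-methylbutanoyloxy)-14-oxogermacra-1(10),4,11(13)-trien-12,6-olide
Product: 25 target, (6S,7R,8S)-15-hydroxy-8-(3-methylbutanoyloxy)-14-oxogermacra-1(10),4,11(13)-trien-12,6-olide (1(10)E, 4E)
Conditions: HF·pyridine, pyridine/THF, 0 °C to rt
Reagents that add atoms: none
Why: Buffered, non-basic fluoride cleavage of the primary TBDPS ether, which should spare the isovalerate, the enal and the α-methylene lactone.

**Compound list**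

1 | prop-2-yn-1-ol | C#CCO | starting material
2 | bromoethene | C=CBr | starting material
3 | pent-4-en-2-yn-1-ol | C=CC#CCO | intermediate
4 | 2-(2-bromoethyl)-1,3-dioxolane | BrCCC1OCCO1 | starting material
5 | [2-(1,3-dioxolan-2-yl)ethyl]magnesium bromide | Br[Mg]CCC1OCCO1 | intermediate
6 | cyclic alkenylmagnesium alkoxide (Mg on C5 and on the C15 oxygen, drawn as the monomer) | C=CC1=C(CCC2OCCO2)CO[Mg]1 | intermediate
7 | (2E)-2-[2-(1,3-dioxolan-2-yl)ethyl]penta-2,4-dien-1-ol | C=C/C=C(/CO)CCC1OCCO1 | intermediate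
8 | tert-butyl{[(2E)-2-[2-(1,3-dioxolan-2-yl)ethyl]penta-2,4-dien-1-yl]oxy}diphenylsilane | C=C/C=C(/CO[Si](c1ccccc1)(c1ccccc1)C(C)(C)C)CCC1OCCO1 | intermediate
9 | (4E)-4-[(tert-butyldiphenylsilyloxy)methyl]hepta-4,6-dienal | C=C/C=C(/CO[Si](c1ccccc1)(c1ccccc1)C(C)(C)C)CCC=O | intermediate
10 | (2R)-but-3-ene-1,2-diol | C=C[C@@H](O)CO | starting material
11 | (2R)-2-hydroxybut-3-en-1-yl 4-methylbenzenesulfonate | C=C[C@@H](O)COS(=O)(=O)c1ccc(C)cc1 | intermediate
12 | (2R)-2-(triethylsilyloxy)but-3-en-1-yl 4-methylbenzenesulfonate | C=C[C@@H](O[Si](CC)(CC)CC)COS(=O)(=O)c1ccc(C)cc1 | intermediate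
13 | triethyl phosphonoacetate | CCOC(=O)CP(=O)(OCC)OCC | starting material
14 | triethyl{[(2R)-1-iodobut-3-en-2-yl]oxy}silane | C=C[C@@H](O[Si](CC)(CC)CC)CI | intermediate
15 | ethyl (4S)-2-(diethoxyphosphoryl)-4-(triethylsilyloxy)hex-5-enoate (both C2 epimers) | C=C[C@@H](O[Si](CC)(CC)CC)CC(C(=O)OCC)P(=O)(OCC)OCC | intermediate
16 | ethyl (2E,6E)-6-[(tert-butyldiphenylsilyloxy)methyl]-2-[(2S)-2-(triethylsilyloxy)but-3-en-1-yl]nona-2,6,8-trienoate | C=C[C@@H](O[Si](CC)(CC)CC)C/C(C(=O)OCC)=C\CC/C(CO[Si](c1ccccc1)(c1ccccc1)C(C)(C)C)=C\C=C | intermediate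
17 | (2E,6E)-6-[(tert-butyldiphenylsilyloxy)methyl]-2-[(2S)-2-(triethylsilyloxy)but-3-en-1-yl]nona-2,6,8-trien-1-ol | C=C[C@@H](O[Si](CC)(CC)CC)C/C(CO)=C\CC/C(CO[Si](c1ccccc1)(c1ccccc1)C(C)(C)C)=C\C=C | intermediate
18 | (2E,6E)-6-[(tert-butyldiphenylsilyloxy)methyl]-2-[(2S)-2-(triethylsilyloxy)but-3-en-1-yl]nona-2,6,8-trienal | C=C[C@@H](O[Si](CC)(CC)CC)C/C(C=O)=C\CC/C(CO[Si](c1ccccc1)(c1ccccc1)C(C)(C)C)=C\C=C | intermediate
19 | (1E,5E,7Z,9S)-5-[(tert-butyldiphenylsilyloxy)methyl]-9-(triethylsilyloxy)cyclodeca-1,5,7-triene-1-carbaldehyde (germacrane positions 1(10)E, 4E, 6Z, 8S) | O=C/C1=C/CC/C(CO[Si](c2ccccc2)(c2ccccc2)C(C)(C)C)=C\C=C/[C@@H](O[Si](CC)(CC)CC)C1 | intermediate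
20 | 2-bromoprop-2-enoic acid | C=C(Br)C(=O)O | starting material
21 | allylpalladium carboxylate of divalent palladium, drawn as the C6-bound six-membered palladacycle (η1 form of the η3-allyl over C6–C5–C4; Pd and C11 on the same face) | C=C1C(=O)O[Pd][C@H]2/C=C(/CO[Si](c3ccccc3)(c3ccccc3)C(C)(C)C)CC/C=C(/C=O)C[C@H](O[Si](CC)(CC)CC)[C@@H]12 | intermediate
22 | (6S,7S,8S)-15-(tert-butyldiphenylsilyloxy)-8-(triethylsilyloxy)-14-oxogermacra-1(10),4,11(13)-trien-12,6-olide (1(10)E, 4E; cis-fused lactone; O8 trans to C11) | C=C1C(=O)O[C@H]2/C=C(/CO[Si](c3ccccc3)(c3ccccc3)C(C)(C)C)CC/C=C(/C=O)C[C@H](O[Si](CC)(CC)CC)[C@@H]12 | intermediate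
23 | (6S,7R,8S)-15-(tert-butyldiphenylsilyloxy)-8-hydroxy-14-oxogermacra-1(10),4,11(13)-trien-12,6-olide | C=C1C(=O)O[C@H]2/C=C(/CO[Si](c3ccccc3)(c3ccccc3)C(C)(C)C)CC/C=C(/C=O)C[C@H](O)[C@@H]12 | intermediate
24 | (6S,7R,8S)-15-(tert-butyldiphenylsilyloxy)-8-(3-methylbutanoyloxy)-14-oxogermacra-1(10),4,11(13)-trien-12,6-olide | C=C1C(=O)O[C@H]2/C=C(/CO[Si](c3ccccc3)(c3ccccc3)C(C)(C)C)CC/C=C(/C=O)C[C@H](OC(=O)CC(C)C)[C@@H]12 | intermediate
25 | (6S,7R,8S)-15-hydroxy-8-(3-methylbutanoyloxy)-14-oxogermacra-1(10),4,11(13)-trien-12,6-olide | C=C1C(=O)O[C@H]2/C=C(/CO)CC/C=C(/C=O)C[C@H](OC(=O)CC(C)C)[C@@H]12 | target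

**Step count**

Total: 15 steps. Longest linear sequence: 12 steps (steps 1–4, then 8–15).

**Steps most likely to fail**

Step 12. The carbopalladation may take place on the inner face of the ring (C11 cis to the C8 oxygen), and outer-sphere C–O closure could erode the cis fusion. The fallback keeps the annulation but moves the control of C8 to a later SN2 step. It sets out from 9 and 13 and comes back at 24. The chemistry of steps 5 to 7 is applied to (2S)-but-3-ene-1,2-diol F1: it should give (2S)-2-hydroxybut-3-en-1-yl 4-methylbenzenesulfonate F2, then (2S)-2-(triethylsilyloxy)but-3-en-1-yl 4-methylbenzenesulfonate F3, then with 13, by way of triethyl{[(2S)-1-iodobut-3-en-2-yl]oxy}silane F4 (not isolated), ethyl (4R)-2-(diethoxyphosphoryl)-4-(triethylsilyloxy)hex-5-enoate F5. Olefination with 9 should give the enantiomer of ester 16 F6, i-Bu2AlH the enantiomer of alcohol 17 F7, MnO2 the enantiomer of enal 18 F8, and ring-closing metathesis the enantiomer of macrocycle 19 F9. Annulation with 20 under the conditions of step 12, through the C8-epimeric allylpalladium carboxylate F10 (not isolated), should then place C11 cis to O8 and give the (6S,7S,8R) lactone silyl ether F11, which is correct at C6 and C7. AcOH/THF/H2O should give the (6S,7R,8R) alcohol F12, and Mitsunobu esterification (3-methylbutanoic acid, PPh3, DIAD, toluene, 0 °C to rt) inverts C8 and should give 24.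

Step 11. Intermolecular metathesis (oligomers) may outrun closure of the medium ring, loading next to the bulky allylic silyl ether may be slow, or the ring may close to the (E)-C6=C7 isomer. The fallback replaces the open chain by a substrate with a temporary bridging lactone (C14 carbonyl on O8), which removes the bulky group from the loading alkene and ties C8, C9 and C10 into a ring. It sets out from 16 and comes back at 19. AcOH/THF/H2O should give the hydroxy ester, ethyl (2E,6E)-6-[(tert-butyldiphenylsilyloxy)methyl]-2-[(2S)-2-hydroxybut-3-en-1-yl]nona-2,6,8-trienoate F13, which on warming with PPTS in toluene should lactonise to (3E,5S)-3-{(4E)-4-[(tert-butyldiphenylsilyloxy)methyl]hepta-4,6-dien-1-ylidene}-5-ethenyloxolan-2-one F14. Ring-closing metathesis with the same catalyst should give the bridged bicyclic 14,8-lactone of the ten-membered (4E,6Z)-diene F15. i-Bu2AlH should open it to the macrocyclic C14,C8-diol F16, TESOTf/2,6-lutidine should give the bis(triethylsilyl) ether F17, and Swern oxidation ((COCl)2, DMSO, then Et3N), which converts primary triethylsilyl ethers directly into aldehydes and leaves secondary ones, should give 19.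

Step 2. The organocopper may add in a conjugate sense across the enyne, or the anti selectivity may be lost, giving regio- or stereoisomeric dienols. The fallback builds the C4=C5 alkene by olefination instead of carbometalation. It sets out from 13 and 4 and comes back at 7. Alkylation of the sodium salt of 13 with 4 (NaH, DMF) should give ethyl 2-(diethoxyphosphoryl)-4-(1,3-dioxolan-2-yl)butanoate F18. Horner–Wadsworth–Emmons reaction with acrolein (NaH, THF) should give ethyl (2E)-2-[2-(1,3-dioxolan-2-yl)ethyl]penta-2,4-dienoate F19, and i-Bu2AlH reduction should give 7.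

**Further compounds**

F1 | step 12 | (2S)-but-3-ene-1,2-diol | C=C[C@H](O)CO
F2 | step 12 | (2S)-2-hydroxybut-3-en-1-yl 4-methylbenzenesulfonate | C=C[C@H](O)COS(=O)(=O)c1ccc(C)cc1
F3 | step 12 | (2S)-2-(triethylsilyloxy)but-3-en-1-yl 4-methylbenzenesulfonate | C=C[C@H](O[Si](CC)(CC)CC)COS(=O)(=O)c1ccc(C)cc1
F4 | step 12 | triethyl{[(2S)-1-iodobut-3-en-2-yl]oxy}silane | C=C[C@H](O[Si](CC)(CC)CC)CI
F5 | step 12 | ethyl (4R)-2-(diethoxyphosphoryl)-4-(triethylsilyloxy)hex-5-enoate | C=C[C@H](O[Si](CC)(CC)CC)CC(C(=O)OCC)P(=O)(OCC)OCC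
F6 | step 12 | enantiomer of ester 16 | C=C[C@H](O[Si](CC)(CC)CC)C/C(C(=O)OCC)=C\CC/C(CO[Si](c1ccccc1)(c1ccccc1)C(C)(C)C)=C\C=C
F7 | step 12 | enantiomer of alcohol 17 | C=C[C@H](O[Si](CC)(CC)CC)C/C(CO)=C\CC/C(CO[Si](c1ccccc1)(c1ccccc1)C(C)(C)C)=C\C=C
F8 | step 12 | enantiomer of enal 18 | C=C[C@H](O[Si](CC)(CC)CC)C/C(C=O)=C\CC/C(CO[Si](c1ccccc1)(c1ccccc1)C(C)(C)C)=C\C=C
F9 | step 12 | enantiomer of macrocycle 19 | O=C/C1=C/CC/C(CO[Si](c2ccccc2)(c2ccccc2)C(C)(C)C)=C\C=C/[C@H](O[Si](CC)(CC)CC)C1
F10 | step 12 | C8-epimeric allylpalladium carboxylate (drawn as the C6-bound palladacycle) | C=C1C(=O)O[Pd][C@H]2/C=C(/CO[Si](c3ccccc3)(c3ccccc3)C(C)(C)C)CC/C=C(/C=O)C[C@@H](O[Si](CC)(CC)CC)[C@@H]12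
F11 | step 12 | (6S,7S,8R)-15-(tert-butyldiphenylsilyloxy)-8-(triethylsilyloxy)-14-oxogermacra-1(10),4,11(13)-trien-12,6-olide | C=C1C(=O)O[C@H]2/C=C(/CO[Si](c3ccccc3)(c3ccccc3)C(C)(C)C)CC/C=C(/C=O)C[C@@H](O[Si](CC)(CC)CC)[C@@H]12
F12 | step 12 | (6S,7R,8R)-15-(tert-butyldiphenylsilyloxy)-8-hydroxy-14-oxogermacra-1(10),4,11(13)-trien-12,6-olide | C=C1C(=O)O[C@H]2/C=C(/CO[Si](c3ccccc3)(c3ccccc3)C(C)(C)C)CC/C=C(/C=O)C[C@@H](O)[C@@H]12
F13 | step 11 | ethyl (2E,6E)-6-[(tert-butyldiphenylsilyloxy)methyl]-2-[(2S)-2-hydroxybut-3-en-1-yl]nona-2,6,8-trienoate | C=C[C@@H](O)C/C(C(=O)OCC)=C\CC/C(CO[Si](c1ccccc1)(c1ccccc1)C(C)(C)C)=C\C=C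
F14 | step 11 | (3E,5S)-3-{(4E)-4-[(tert-butyldiphenylsilyloxy)methyl]hepta-4,6-dien-1-ylidene}-5-ethenyloxolan-2-one | C=C[C@@H]1C/C(=C\CC/C(CO[Si](c2ccccc2)(c2ccccc2)C(C)(C)C)=C\C=C)C(=O)O1
F15 | step 11 | bridged bicyclic 14,8-lactone of the ten-membered (1(10)E,4E,6Z)-triene, 8S, 15-O-TBDPS | O=C1O[C@@H]2/C=C\C=C(CO[Si](c3ccccc3)(c3ccccc3)C(C)(C)C)/CC/C=C1\C2
F16 | step 11 | macrocyclic diol: (1(10)E,4E,6Z,8S)-triene with C14 hydroxymethyl, C8 hydroxyl, 15-O-TBDPS | OC/C1=C/CC/C(CO[Si](c2ccccc2)(c2ccccc2)C(C)(C)C)=C\C=C/[C@@H](O)C1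
F17 | step 11 | bis(triethylsilyl) ether of the macrocyclic diol | CC[Si](CC)(CC)OC/C1=C/CC/C(CO[Si](c2ccccc2)(c2ccccc2)C(C)(C)C)=C\C=C/[C@@H](O[Si](CC)(CC)CC)C1
F18 | step 2 | ethyl 2-(diethoxyphosphoryl)-4-(1,3-dioxolan-2-yl)butanoate | CCOC(=O)C(CCC1OCCO1)P(=O)(OCC)OCC
F19 | step 2 | ethyl (2E)-2-[2-(1,3-dioxolan-2-yl)ethyl]penta-2,4-dienoate | C=C/C=C(/C(=O)OCC)CCC1OCCO1
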